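(The readings were computed for substances that don't exist; noise was put on by code.)

Take one ratio: product at the last reading over partner charged. In the south-west run it is 0.439, and we call this the partner's share. We want it for the south run, which has more partner.

| flask | substrate | partner | catalyst | time |
|---|---|---|---|---|
| south-east | 0.300 M | 0.450 M | 0.0300 M |  |
| east | 0.150 M | 0.300 M | 0.0300 M |  |
| south-west | 0.900 M | 0.450 M | 0.0300 M |  |
| south | 1.50 M | 2.20 M | 0.0300 M | 9.5 h |

| run | time / h | [product] / M |
|---|---|---|
| south-east run | 1.9 | 0.0793 |
| south-east run | 3.8 | 0.1390 |
| south-east run | 5.7 | 0.1732 |
| south-east run | 7.6 | 0.1829 |
| south-east run | 9.5 | 0.1904 |
| east run | 1.9 | 0.0416 |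
| east run | 3.8 | 0.0745 |
| east run | 5.7 | 0.0955 |
| east run | 7.6 | 0.1061 |
| east run | 9.5 | 0.1082 |
| south-west run | 1.9 | 0.0817 |
| south-west run | 3.8 | 0.1502 |
| south-west run | 5.7 | 0.1763 |
| south-west run | 7.6 | 0.1936 |
| south-west run | 9.5 | 0.1977 |

(scatter of a reading: 0.002 M)

* the exponent of [substrate] in the starting rate at the charge of the south-east run (at the point where two percent of the substrate have become product) (one fixed amount of product, the same in the runs compared)
* the exponent of [partner] in the starting rate at the charge of the south-east run (at the point where two percent of the substrate have become product)
* the east run starts with 0.150 M less of substrate and of partner than the south-east run, and with no product. Compared where both hold the same amount of substrate, once fifteen percent of what the east run was charged with has turned into product, is the east run faster, slower or alike (within a tenth)?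
* product in the south run at 9.5 h, as a share of the substrate charged

- Overall: substrate + partner -> product, with catalyst as catalyst.
- Constant volume, constant temperature.
- Bound and free are read together.
- An order is taken over about fifteen percent of the charge, up and down.

| run | last product over partner charged | last product over substrate charged |
|---|---|---|
| south-east | 0.423 | 0.635 |
| east | 0.361 | 0.721 |
| south-west | 0.439 | 0.220 |

We build our reckoning one process at a time, starting with the main step. Between the south-east and south-west runs the substrate charge grows 3.00 times, yet the first readings stand in a ratio of 1.03. That gives a substrate order of about 0.0271, so we take the rate as near zero order in substrate at these charges. The east run, on 0.667 of the south-east run's partner, gives 0.525 of its first reading, though its substrate differs too. This pair taken by itself gives a partner order of 1.59, but we choose the round value of first order as our working assumption. With this step alone, the south run's ceiling is its substrate, the limiting reagent: 100% of the substrate, or a partner's share of 0.682.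

The second process comes from the table. At the last readings of the three runs, the fraction of substrate turned runs from 0.220 to 0.721, while the partner's share runs only from 0.361 to 0.439. We therefore suppose that partner has a second exit, also first order in partner. The two exits then keep a fixed ratio, and the share does not move with the partner charge.

The rest shows in the east run, whose share is lower than the south-west run's. So the share is not strictly constant, and we use the south-west value, from the earlier run with the most substrate. By this estimate the south run makes 0.967 M, less than its substrate charge, and this product is 64.4% of that charge.

At equal substrate the south-east run is near its 5.7 h reading and the east run near its start. The east run's first interval gives 0.0219 M h⁻¹, and the south-east run's next interval gives 5.11 mM h⁻¹, so we estimate that the east run is faster.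

The forecast gives a substrate order of 0.25, a partner order of 1, an east run that is faster, and 50% for the south run. Its ground is that “the catalyst appears to die on a clock”. Our 64.4% differs from it.

The flask gives a substrate order of 0.034, a partner order of 1.1, an east run that is faster, and 74.4% for the south run, above both 64.4% and 50%.

    active catalyst + substrate ⇌ catalyst-substrate complex, settled at all times (64.10 M⁻¹)
    catalyst-substrate complex + partner → product + active catalyst + by-product (7.884 M⁻¹ h⁻¹)
    catalyst + partner → active catalyst + partner (2.858 M⁻¹ h⁻¹)
    partner → lost reagent (0.2027 h⁻¹)

The south run's partner's share comes to 0.507, not the 0.439 read from the south-west run. The shortfall from complete conversion is due to the step from partner to lost reagent. The south run computed without that step proves it: its product reaches 100% of the substrate, which is a partner's share of 0.682.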